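**Plan**

1. Numbering (germacrane): ten-membered ring C1–C10. The lactone ring is O–C6–C7–C11–C12(=O). C13 is the exocyclic CH2 on C11, C14 the CO2Me carbon on C10, C15 the CH3 on C4.
2. Cuts: C11=C13 (olefination), C4=C5 (ring-closing metathesis), the acyl–O9 and acyl–O8 ester bonds, C9–C10 (alkenyl–aldehyde coupling), then C7–C11 of the γ-lactone. The last cut leads back to the phosphonoacetate of a C5–C9 epoxy alcohol.
3. Enabling feature: in the lactone ring, C7 carries C11 next to the ring oxygen on C6 and anti to the acyloxy oxygen on C8. The array O6–C6–C7(C11)–C8–O8 is therefore the imprint of a 5-exo, anti opening of a trans-C7/C8 epoxide by a carbanion hung on O6. That one event closes the lactone, inverts C7, frees O8 alone (so O8 and O9 are told apart) and plants the latent methylene.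
4. Forward order: C5–C9 chain → epoxide → γ-lactone (first ring) → O8 ester → C9 aldehyde joined to the C10/C14/C1–C4/C15 iodide → O9 ester → ten-membered ring → C13 methylene → desilylation.
5. Stereochemistry: C6, C7 and C8 come from one Sharpless kinetic-resolution epoxidation (C7 is then inverted). C9 comes from Felkin–Anh addition next to C8, the epoxyangelate from a Sharpless epoxidation, the hydroxy ester from an Evans syn aldol. The C1=C10 geometry comes from an iodo-Wittig reaction and the cis C4=C5 alkene from ring strain in the metathesis.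
6. The diethyl phosphonate is the only helper group. It acidifies C11 for the key step, masks the Michael acceptor through coupling and metathesis, and leaves as phosphate when C13 is installed.

Key step: step 5

Remark: 9, 14–16, 22, 29 and 30 are carried as mixtures of epimers at C11 (no stereo mark in their SMILES), because this centre becomes sp2 in step 20.

**Route**

Step 1
Reactants: 1 (tert-butyldimethylsilyloxy)acetaldehyde; 2 (triphenylphosphoranylidene)acetaldehyde
Product: 3 (E)-4-(tert-butyldimethylsilyloxy)but-2-enal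
Conditions: toluene, 80 °C
Reagents that add atoms: none
Why: Wittig olefination with the stabilised formyl ylide should give the E-enal, whose geometry later becomes the trans-epoxide.

Step 2
Reactants: 3 (E)-4-(tert-butyldimethylsilyloxy)but-2-enal; 4 vinylmagnesium bromide
Product: 5 racemic (E)-6-(tert-butyldimethylsilyloxy)hexa-1,4-dien-3-ol
Conditions: THF, −78 °C; then sat. aq. NH4Cl
Reagents that add atoms: none
Why: Grignard 1,2-addition to the enal is fast at low temperature, and the new carbinol centre C6 is made racemic on purpose because step 3 sorts it.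

Step 3
Reactants: 5 racemic (E)-6-(tert-butyldimethylsilyloxy)hexa-1,4-dien-3-ol
Product: 6 (1R)-1-[(2R,3R)-3-(tert-butyldimethylsilyloxymethyl)oxiran-2-yl]prop-2-en-1-ol (erythro epoxy alcohol, trans-epoxide)
Conditions: Ti(OiPr)4 (0.15 equiv), D-(−)-DIPT (0.2 equiv), t-BuOOH (0.45 equiv), 4 Å MS, CH2Cl2, −20 °C
Reagents that add atoms: tert-butyl hydroperoxide, CC(C)(C)OO
Why: Sharpless kinetic-resolution epoxidation: with D-(−)-DIPT the (R)-carbinol is the fast enantiomer, its E-disubstituted C7=C8 alkene is both the matched and the more nucleophilic one (the vinyl group is mismatched and monosubstituted), and oxygen delivery should give the erythro trans-epoxy alcohol, so that C6, C7 and C8 are fixed together while the (S)-alcohol stays behind.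

Step 4
Reactants: 6 epoxy alcohol; 7 (diethoxyphosphoryl)acetic acid
Product: 8 (1R)-1-[(2R,3R)-3-(tert-butyldimethylsilyloxymethyl)oxiran-2-yl]prop-2-en-1-yl (diethoxyphosphoryl)acetate
Conditions: DCC, DMAP (cat.), CH2Cl2, 0 °C → rt
Reagents that add atoms: none
Why: Steglich esterification runs under neutral conditions, so neither Payne rearrangement of the epoxy alcohol nor allylic transposition is expected and no stereocentre is touched.

Step 5
Reactants: 8 epoxy phosphonoacetate
Product: 9 diethyl {(4R,5R)-5-ethenyl-4-[(1S)-1-hydroxy-2-(tert-butyldimethylsilyloxy)ethyl]-2-oxooxolan-3-yl}phosphonate (trans-4,5-lactone; germacrane 6R,7R,8S; C11 epimers)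
Conditions: LiClO4 (2 equiv), DBU (1.1 equiv), MeCN (0.02 M), 0 → 45 °C; then pH 7 buffer
Reagents that add atoms: none
Why: Proposed new method: soft enolisation (Li+ chelation of the phosphonoacetate with DBU, as in Masamune–Roush olefinations) gives the stabilised C11 carbanion, which should attack the Li+-activated epoxide at C7 from the rear, break the C7–O bond and leave the oxygen on C8, after which the C8 alkoxide takes the acidic C11–H of the new α-phosphono lactone, so that the hydroxyl group is released and the charge rests in an unreactive chelated carbanion. The closest known reaction types are the intramolecular Michael addition of O-tethered phosphonoacetates to enones in telescoped Michael/olefination sequences, the exo-selective cyclisation of epoxides that carry tethered bis-activated carbanions, and the intermolecular opening of epoxides by phosphonoacetate anions; what has not been shown is an epoxide as acceptor for the ester-tethered phosphonoacetate. The γ-lactone ring (O–C6–C7–C11–C12) closes in the 5-exo-tet mode, which allows the collinear C11···C7–O alignment, whereas 6-endo attack at C8 needs a far more distorted approach; both epoxide carbons are secondary and equally β-oxygenated, so the tether length decides the regiochemistry. C7 is set by SN2 inversion of the epoxide carbon, C6 and C8 keep the configuration from step 3, the erythro relation places the vinyl group and the C8 chain trans on the forming ring, and C11 arises as an inconsequential epimer mixture that is erased in step 20. The step needs chemoselectivity for epoxide opening over acyl or phosphoryl transfer to O8 (lactone migration, Wadsworth–Emmons cyclopropanation), and the internal proton transfer, the moderate temperature and the greater stability of the trans-disubstituted 6,7-lactone over the cis 7,8-lactone should secure it.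

Step 6
Reactants: 10 angelic acid, (Z)-2-methylbut-2-enoic acid
Product: 11 (Z)-2-methylbut-2-en-1-ol
Conditions: LiAlH4, Et2O, 0 °C; then H2O
Reagents that add atoms: none
Why: Hydride reduction of the acid with LiAlH4 goes 1,2 and should leave the Z-alkene geometry intact.

Step 7
Reactants: 11 (Z)-2-methylbut-2-en-1-ol
Product: 12 [(2R,3S)-2,3-dimethyloxiran-2-yl]methanol
Conditions: Ti(OiPr)4 (0.1 equiv), D-(−)-DIPT (0.13 equiv), t-BuOOH, 4 Å MS, CH2Cl2, −20 °C
Reagents that add atoms: tert-butyl hydroperoxide, CC(C)(C)OO
Why: Sharpless asymmetric epoxidation: D-(−)-DIPT directs oxygen to the face that gives the (2R,3S)-epoxy alcohol, and the syn addition keeps CH2OH and the C3 methyl group cis.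

Step 8
Reactants: 12 [(2R,3S)-2,3-dimethyloxiran-2-yl]methanol
Product: 13 (2S,3S)-2,3-dimethyloxirane-2-carboxylic acid (epoxyangelic acid)
Conditions: RuCl3 (2 mol %), NaIO4, MeCN–EtOAc–H2O, 0 °C → rt
Reagents that add atoms: sodium periodate (oxygen passed on through RuO4), [Na+].[O-]I(=O)(=O)=O
Why: Catalytic RuO4 oxidation takes primary epoxy alcohols to glycidic acids without opening the epoxide; both centres are untouched and only the descriptor at C2 changes.

Step 9
Reactants: 9 hydroxy phosphono lactone; 13 epoxyangelic acid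
Product: 14 O8-epoxyangelate of 9 (6R,7S,8S; C9 still CH2OTBS)
Conditions: 2-methyl-6-nitrobenzoic anhydride (MNBA), DMAP, Et3N, CH2Cl2, rt
Reagents that add atoms: none
Why: Shiina esterification couples hindered acids and secondary alcohols under mild base, O8 is the only free hydroxyl group, and Et3N/DMAP are too weak to deprotonate C11 to a useful extent.

Step 10
Reactants: 14 O8-epoxyangelate silyl ether
Product: 15 primary alcohol (C9–OH) of 14
Conditions: HF·pyridine, pyridine, THF, 0 °C
Reagents that add atoms: none
Why: Fluoride cleavage of the primary silyl ether in a buffered acidic medium should avoid the base-induced O8→O9 acyl shift and spares phosphonate, epoxide and lactone.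

Step 11
Reactants: 15 primary alcohol
Product: 16 α-acyloxy aldehyde (C9 = CHO)
Conditions: Dess–Martin periodinane, CH2Cl2, 0 °C → rt
Reagents that add atoms: none
Why: Dess–Martin oxidation is neutral and fast, so the α-acyloxy aldehyde should form without epimerisation at C8 and is used at once.

Step 12
Reactants: 17 4-methylpent-4-en-1-ol
Product: 18 4-methylpent-4-enal
Conditions: TEMPO (10 mol %), PhI(OAc)2, CH2Cl2, rt
Reagents that add atoms: none
Why: TEMPO/PhI(OAc)2 oxidation stops at the aldehyde and does not touch the 1,1-disubstituted alkene.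

Step 13
Reactants: 18 4-methylpent-4-enal; 19 methyl (triphenylphosphoranylidene)acetate
Product: 21 methyl (Z)-2-iodo-6-methylhepta-2,6-dienoate, via iodo ylide 20 (not isolated)
Conditions: 19, NIS, CH2Cl2, −20 °C; then 18, −20 °C → rt
Reagents that add atoms: N-iodosuccinimide, O=C1CCC(=O)N1I
Why: Iodination of the stabilised ylide and Wittig olefination in one flask should place the ester trans to the alkyl chain, i.e. give the Z-iodide whose iodine marks the place of C9.

Step 14
Reactants: 16 α-acyloxy aldehyde; 21 methyl (Z)-2-iodo-6-methylhepta-2,6-dienoate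
Product: 22 C9 allylic alcohol (6R,7S,8S,9R; 1(10)E enoate; seco-diene)
Conditions: CrCl2 (6 equiv), NiCl2 (1 mol % of the CrCl2), DMSO–THF, rt; then H2O
Reagents that add atoms: none
Why: Nozaki–Hiyama–Kishi coupling is non-basic (no olefination by the resident phosphonate) and retains alkenyl geometry, and C9 should be set by polar Felkin–Anh attack anti to the C8 acyloxy group, which gives the 8,9-erythro (9R) alcohol.

Step 15
Reactants: 23 (R)-4-benzyl-3-propanoyloxazolidin-2-one; 24 acetaldehyde
Product: 26 (R)-4-benzyl-3-[(2R,3S)-3-hydroxy-2-methylbutanoyl]oxazolidin-2-one, via boron enolate 25 (not isolated)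
Conditions: Bu2BOTf, Et3N, CH2Cl2, 0 °C; 24, −78 → 0 °C; then H2O2, MeOH, pH 7 buffer
Reagents that add atoms: none
Why: Evans syn aldol: the Z-boron enolate reacts through a chair transition state on the face opposite the benzyl group of the (R)-auxiliary, which sets (2R,3S).

Step 16
Reactants: 26 syn aldol adduct
Product: 27 triethylsilyl ether of 26
Conditions: TESCl, imidazole, CH2Cl2, 0 °C → rt
Reagents that add atoms: chlorotriethylsilane, CC[Si](Cl)(CC)CC
Why: Standard silylation; the triethylsilyl group is chosen because it can leave at the end under conditions that the methylene lactone and the epoxy ester tolerate.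

Step 17
Reactants: 27 silylated imide
Product: 28 (2R,3S)-2-methyl-3-(triethylsilyloxy)butanoic acid
Conditions: LiOH, H2O2, THF–H2O, 0 °C; Na2SO3; then dil. HCl to pH 4
Reagents that add atoms: hydrogen peroxide (as LiOOH), OO
Why: LiOOH attacks the exocyclic imide carbonyl selectively, so the auxiliary should leave without epimerisation at C2 or loss of the silyl ether.

Step 18
Reactants: 22 C9 alcohol; 28 (2R,3S)-2-methyl-3-(triethylsilyloxy)butanoic acid
Product: 29 8,9-diester seco-diene
Conditions: MNBA, DMAP, Et3N, CH2Cl2, rt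
Reagents that add atoms: none
Why: Shiina esterification of the only free hydroxyl group (O9) under mild base should avoid O8/O9 acyl exchange and allylic substitution of the new ester.

Step 19
Reactants: 29 seco-diene
Product: 30 11-(diethoxyphosphoryl) (1(10)E,4Z,6R,7S,8S,9R)-germacra-1(10),4-dien-12,6-olide with the 14-methyl ester, the 8-epoxyangelate and the 9-(silyloxy)methylbutanoate
Conditions: second-generation Grubbs catalyst (15 mol %), 1,4-benzoquinone (30 mol %), toluene (1 mM), 80 °C
Reagents that add atoms: none
Why: Ring-closing metathesis between the vinyl group on C6 and the 1,1-disubstituted alkene at C4 (closure of ten-membered carbocycles with a trisubstituted alkene has precedent); the electron-poor C1=C10 enoate is inert, the methylene lactone is still masked, and ring strain should allow only the cis (4Z) ring alkene.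

Step 20
Reactants: 30 macrocyclic phosphono lactone
Product: 31 triethylsilyl ether of the target
Conditions: K2CO3, aq. HCHO (37 %), THF, 0 °C
Reagents that add atoms: formaldehyde, C=O
Why: Horner–Wadsworth–Emmons olefination of α-phosphono lactones with formaldehyde runs with weak base at 0 °C, removes the helper group and the C11 centre, and should spare the four esters.

Step 21
Reactants: 31 triethylsilyl ether of the target
Product: 32 CNP0135583.1 (target)
Conditions: HF·pyridine, pyridine, THF, 0 °C
Reagents that add atoms: none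
Why: Buffered HF·pyridine removes the triethylsilyl ether without base, so retro-aldol cleavage, acyl migration and addition to the methylene lactone are avoided.

**Compound list**

1 | (tert-butyldimethylsilyloxy)acetaldehyde | O=CCO[Si](C)(C)C(C)(C)C | starting material
2 | (triphenylphosphoranylidene)acetaldehyde | O=CC=P(c1ccccc1)(c1ccccc1)c1ccccc1 | starting material
3 | (E)-4-(tert-butyldimethylsilyloxy)but-2-enal | O=C/C=C/CO[Si](C)(C)C(C)(C)C | intermediate
4 | vinylmagnesium bromide | C=C[Mg]Br | starting material
5 | racemic (E)-6-(tert-butyldimethylsilyloxy)hexa-1,4-dien-3-ol | C=CC(O)/C=C/CO[Si](C)(C)C(C)(C)C | intermediate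
6 | (1R)-1-[(2R,3R)-3-(tert-butyldimethylsilyloxymethyl)oxiran-2-yl]prop-2-en-1-ol | C=C[C@@H](O)[C@H]1O[C@@H]1CO[Si](C)(C)C(C)(C)C | intermediate
7 | (diethoxyphosphoryl)acetic acid | OC(=O)CP(=O)(OCC)OCC | starting material
8 | (diethoxyphosphoryl)acetate of 6 | C=C[C@@H](OC(=O)CP(=O)(OCC)OCC)[C@H]1O[C@@H]1CO[Si](C)(C)C(C)(C)C | intermediate
9 | diethyl {(4R,5R)-5-ethenyl-4-[(1S)-1-hydroxy-2-(tert-butyldimethylsilyloxy)ethyl]-2-oxooxolan-3-yl}phosphonate | C=C[C@H]1OC(=O)C(P(=O)(OCC)OCC)[C@@H]1[C@H](O)CO[Si](C)(C)C(C)(C)C | intermediate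
10 | angelic acid | C/C=C(/C)C(=O)O | starting material
11 | (Z)-2-methylbut-2-en-1-ol | C/C=C(/C)CO | intermediate
12 | [(2R,3S)-2,3-dimethyloxiran-2-yl]methanol | OC[C@@]1(C)O[C@H]1C | intermediate
13 | (2S,3S)-2,3-dimethyloxirane-2-carboxylic acid | OC(=O)[C@@]1(C)O[C@H]1C | intermediate
14 | O8-epoxyangelate of 9 | C=C[C@H]1OC(=O)C(P(=O)(OCC)OCC)[C@@H]1[C@H](OC(=O)[C@@]2(C)O[C@H]2C)CO[Si](C)(C)C(C)(C)C | intermediate
15 | C9 primary alcohol | C=C[C@H]1OC(=O)C(P(=O)(OCC)OCC)[C@@H]1[C@H](OC(=O)[C@@]2(C)O[C@H]2C)CO | intermediate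
16 | C9 aldehyde | C=C[C@H]1OC(=O)C(P(=O)(OCC)OCC)[C@@H]1[C@H](OC(=O)[C@@]2(C)O[C@H]2C)C=O | intermediate
17 | 4-methylpent-4-en-1-ol | C=C(C)CCCO | starting material
18 | 4-methylpent-4-enal | C=C(C)CCC=O | intermediate
19 | methyl (triphenylphosphoranylidene)acetate | COC(=O)C=P(c1ccccc1)(c1ccccc1)c1ccccc1 | starting material
20 | methyl iodo(triphenylphosphoranylidene)acetate | COC(=O)C(I)=P(c1ccccc1)(c1ccccc1)c1ccccc1 | intermediate
21 | methyl (Z)-2-iodo-6-methylhepta-2,6-dienoate | C=C(C)CC/C=C(/C(=O)OC)I | intermediate
22 | C9 allylic alcohol, seco-diene (6R,7S,8S,9R) | C=C[C@H]1OC(=O)C(P(=O)(OCC)OCC)[C@@H]1[C@H](OC(=O)[C@@]2(C)O[C@H]2C)[C@H](O)/C(C(=O)OC)=C\CCC(C)=C | intermediate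
23 | (R)-4-benzyl-3-propanoyloxazolidin-2-one | CCC(=O)N1[C@H](Cc2ccccc2)COC1=O | starting material
24 | acetaldehyde | CC=O | starting material
25 | (Z)-dibutylboron enolate of 23 | C/C=C(\OB(CCCC)CCCC)N1[C@H](Cc2ccccc2)COC1=O | intermediate
26 | (R)-4-benzyl-3-[(2R,3S)-3-hydroxy-2-methylbutanoyl]oxazolidin-2-one | O=C([C@H](C)[C@H](C)O)N1[C@H](Cc2ccccc2)COC1=O | intermediate
27 | triethylsilyl ether of 26 | O=C([C@H](C)[C@H](C)O[Si](CC)(CC)CC)N1[C@H](Cc2ccccc2)COC1=O | intermediate
28 | (2R,3S)-2-methyl-3-(triethylsilyloxy)butanoic acid | OC(=O)[C@H](C)[C@H](C)O[Si](CC)(CC)CC | intermediate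
29 | 8,9-diester seco-diene | C=C[C@H]1OC(=O)C(P(=O)(OCC)OCC)[C@@H]1[C@H](OC(=O)[C@@]2(C)O[C@H]2C)[C@H](OC(=O)[C@H](C)[C@H](C)O[Si](CC)(CC)CC)/C(C(=O)OC)=C\CCC(C)=C | intermediate
30 | macrocyclic α-phosphono lactone | CCOP(=O)(OCC)C1C(=O)O[C@@H]2/C=C(/C)CC/C=C(/C(=O)OC)[C@@H](OC(=O)[C@H](C)[C@H](C)O[Si](CC)(CC)CC)[C@@H](OC(=O)[C@@]3(C)O[C@H]3C)[C@@H]12 | intermediate
31 | triethylsilyl ether of the target | C=C1C(=O)O[C@@H]2/C=C(/C)CC/C=C(/C(=O)OC)[C@@H](OC(=O)[C@H](C)[C@H](C)O[Si](CC)(CC)CC)[C@@H](OC(=O)[C@@]3(C)O[C@H]3C)[C@@H]12 | intermediate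
32 | CNP0135583.1 | C=C1C(=O)O[C@@H]2/C=C(/C)CC/C=C(/C(=O)OC)[C@@H](OC(=O)[C@H](C)[C@H](C)O)[C@@H](OC(=O)[C@@]3(C)O[C@H]3C)[C@@H]12 | target

**Step count**

Total step count: 21. Longest linear sequence: 13 steps (1–5, 9–11, 14, 18–21).

**Steps most likely to fail**

Step 5.
- **What may go wrong:** the soft carbanion may open the internal epoxide too slowly. Lactone migration to O8, phosphoryl transfer followed by cyclopropane formation, or 6-endo attack could then take over.
- **Fallback (known chemistry; sets out from 5, comes back at 9):** the epoxide acceptor is replaced by an enal and O8 is brought in afterwards.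
 - Kinetic-resolution epoxidation of 5 with L-(+)-DIPT, taken past half conversion, turns the (S)-alcohol into the enantiomeric epoxy alcohol F1 (discarded) and leaves the (R)-dienol F2.
 - DCC/DMAP coupling with 7 gives the dienyl phosphonoacetate F3. HF·pyridine frees the allylic alcohol F4, and MnO2 gives the enal F5.
 - Cs2CO3 (cat.) in dilute THF closes the same C7–C11 bond by 5-exo-trig intramolecular Michael addition. This is the first half of the telescoped Michael/olefination chemistry of phosphonoacetates, and it gives the trans-lactone aldehyde F6.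
 - D-proline-catalysed α-aminoxylation with nitrosobenzene gives the (8S)-anilinooxy aldehyde F7, which NaBH4 reduces in the same flask to the anilinooxy alcohol F8.
 - Zn/AcOH cleaves the N–O bond to the diol F9, and TBSCl/imidazole silylates the primary hydroxyl group to give 9.

Step 19.
- **What may go wrong:** oligomerisation through the unhindered vinyl group may outrun closure onto the 1,1-disubstituted alkene, and the catalyst may decay at the temperature needed.
- **Fallback (sets out from 16, comes back at 30):** relay ring-closing metathesis, in which a sacrificial tether delivers the ruthenium to C4.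
 - Geraniol is O-allylated (NaH, allyl bromide) to allyl geranyl ether F10.
 - mCPBA epoxidises the remote trisubstituted alkene to the epoxide F11, and H5IO6 cleaves it to (E)-6-(allyloxy)-4-methylhex-4-enal F12.
 - The protocol of step 13 (19, NIS, then the aldehyde) gives the relay iodide F13.
 - CrCl2/NiCl2 coupling with 16 gives the relay alcohol F14, and MNBA esterification with 28 gives the relay triene F15.
 - The catalyst loads on the allyl ether, expels 2,5-dihydrofuran and so becomes the alkylidene on C4. Closure onto the unhindered vinyl group then gives 30.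

Step 14.
- **What may go wrong:** the ester-bearing alkenylchromium may lose its alkene geometry through an oxygen-bound allenolate form, and facial selectivity at the aldehyde may be insufficient.
- **Fallback (sets out from 21 and 16, comes back at 22):** the coupling partner is taken to an oxidation level that cannot form an allenolate, and the ester is restored afterwards.
 - Diisobutylaluminium hydride reduces 21 to (Z)-2-iodo-6-methylhepta-2,6-dien-1-ol F16.
 - CrCl2/NiCl2 coupling with 16 gives the C9,C14-diol F17.
 - TEMPO/PhI(OAc)2 oxidises the primary allylic alcohol selectively to the enal F18.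
 - Pinnick oxidation (NaClO2, NaH2PO4, 2-methylbut-2-ene) gives the acid F19.
 - Me3SiCHN2 gives 22; the lactone is still masked and cannot add the diazo compound.

**Further compounds**

F1 | step 5 | (1S)-1-[(2S,3S)-3-(tert-butyldimethylsilyloxymethyl)oxiran-2-yl]prop-2-en-1-ol (enantiomer of 6) | C=C[C@H](O)[C@@H]1O[C@H]1CO[Si](C)(C)C(C)(C)C
F2 | step 5 | (R,E)-6-(tert-butyldimethylsilyloxy)hexa-1,4-dien-3-ol | C=C[C@@H](O)/C=C/CO[Si](C)(C)C(C)(C)C
F3 | step 5 | (diethoxyphosphoryl)acetate of F2 | C=C[C@@H](OC(=O)CP(=O)(OCC)OCC)/C=C/CO[Si](C)(C)C(C)(C)C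
F4 | step 5 | (R,E)-6-hydroxyhexa-1,4-dien-3-yl (diethoxyphosphoryl)acetate | C=C[C@@H](OC(=O)CP(=O)(OCC)OCC)/C=C/CO
F5 | step 5 | (R,E)-6-oxohexa-1,4-dien-3-yl (diethoxyphosphoryl)acetate | C=C[C@@H](OC(=O)CP(=O)(OCC)OCC)/C=C/C=O
F6 | step 5 | trans-lactone aldehyde, diethyl [5-ethenyl-2-oxo-4-(2-oxoethyl)oxolan-3-yl]phosphonate | C=C[C@H]1OC(=O)C(P(=O)(OCC)OCC)[C@@H]1CC=O
F7 | step 5 | (8S)-anilinooxy aldehyde | C=C[C@H]1OC(=O)C(P(=O)(OCC)OCC)[C@@H]1[C@H](ONc2ccccc2)C=O
F8 | step 5 | (8S)-anilinooxy alcohol | C=C[C@H]1OC(=O)C(P(=O)(OCC)OCC)[C@@H]1[C@H](ONc2ccccc2)CO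
F9 | step 5 | C8,C9-diol (desilyl 9) | C=C[C@H]1OC(=O)C(P(=O)(OCC)OCC)[C@@H]1[C@H](O)CO
F10 | step 19 | allyl geranyl ether | CC(C)=CCC/C(C)=C/COCC=C
F11 | step 19 | 6,7-epoxide of allyl geranyl ether | CC1(C)OC1CC/C(C)=C/COCC=C
F12 | step 19 | (E)-6-(allyloxy)-4-methylhex-4-enal | O=CCC/C(C)=C/COCC=C
F13 | step 19 | methyl (2Z,6E)-8-(allyloxy)-2-iodo-6-methylocta-2,6-dienoate | COC(=O)/C(I)=C/CC/C(C)=C/COCC=C
F14 | step 19 | relay C9 alcohol | C=C[C@H]1OC(=O)C(P(=O)(OCC)OCC)[C@@H]1[C@H](OC(=O)[C@@]2(C)O[C@H]2C)[C@H](O)/C(C(=O)OC)=C\CC/C(C)=C/COCC=C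
F15 | step 19 | relay 8,9-diester triene | C=C[C@H]1OC(=O)C(P(=O)(OCC)OCC)[C@@H]1[C@H](OC(=O)[C@@]2(C)O[C@H]2C)[C@H](OC(=O)[C@H](C)[C@H](C)O[Si](CC)(CC)CC)/C(C(=O)OC)=C\CC/C(C)=C/COCC=C
F16 | step 14 | (Z)-2-iodo-6-methylhepta-2,6-dien-1-ol | C=C(C)CC/C=C(/CO)I
F17 | step 14 | C9,C14-diol | C=C[C@H]1OC(=O)C(P(=O)(OCC)OCC)[C@@H]1[C@H](OC(=O)[C@@]2(C)O[C@H]2C)[C@H](O)/C(CO)=C\CCC(C)=C
F18 | step 14 | C14 enal | C=C[C@H]1OC(=O)C(P(=O)(OCC)OCC)[C@@H]1[C@H](OC(=O)[C@@]2(C)O[C@H]2C)[C@H](O)/C(C=O)=C\CCC(C)=C
F19 | step 14 | C14 acid | C=C[C@H]1OC(=O)C(P(=O)(OCC)OCC)[C@@H]1[C@H](OC(=O)[C@@]2(C)O[C@H]2C)[C@H](O)/C(C(=O)O)=C\CCC(C)=C
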